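**Strategy.** Ring C is not made from a chalcone. C2 of the target is a para-hydroxybenzylic carbon of ring B, and the unit ring B–C2–C3(OH)–C4 is the skeleton of D-tyrosine. The O1–C2 bond is therefore cut back to a benzylic C–H bond. An open-chain (R)-α-hydroxydihydrochalcone, whose only stereocentre (C3) comes from D-tyrosine, is dehydrogenated to a ring-B p-quinone methide. The ortho-hydroxyl of ring A (future O1) traps it. One operation closes the pyranone ring and sets C2 trans to C3. Because o-prenylphenols do not survive this oxidation, C6 and C3' are carried as C–Br, and both prenyl groups are installed afterwards in one twofold coupling.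

Key step: step 8

Remark: CIP analysis of the given SMILES gives (2R,3R), the 2,3-trans dihydroflavonol. Flavonoid numbering (O1, C2–C8a, C1'–C6') is used for the future ring atoms of open-chain compounds too. D-tyrosine, 4,6-dibromoresorcinol and tributyl(3-methylbut-2-en-1-yl)stannane are taken as commercial.

Step 1
Reactants: 1 D-tyrosine
Product: 2 3-bromo-D-tyrosine
Conditions: Br2 (1.0 equiv), 33% HBr/AcOH, rt
Reagents that add atoms: bromine, BrBr
Why: Electrophilic aromatic bromination, in which the amine is masked as its ammonium salt, the phenol directs ortho (para is blocked), one equivalent of bromine should stop at the monobromide, and the α-stereocentre takes no part.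

Step 2
Reactants: 2 3-bromo-D-tyrosine
Product: 5 (R)-3-(3-bromo-4-hydroxyphenyl)-2-hydroxypropanoic acid, via diazonium carboxylate 3 (not isolated), via alpha-lactone 4 (not isolated)
Conditions: NaNO2 (1.5 equiv), 1 M aq H2SO4, 0 °C to rt
Reagents that add atoms: water, O
Why: Diazotisation and hydroxy-deamination of an α-amino acid, in which the carboxylate displaces N2 from 3 with inversion to give 4 and water opens 4 with a second inversion, so the net retention fixes the future C3 as R.

Step 3
Reactants: 5 (R)-3-(3-bromo-4-hydroxyphenyl)-2-hydroxypropanoic acid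
Product: 6 (R)-3-(3-bromo-4-hydroxyphenyl)-2-hydroxy-N-methoxy-N-methylpropanamide
Conditions: MeNH(OMe)·HCl, EDC·HCl, HOBt, N-methylmorpholine, DMF, 0 °C to rt
Reagents that add atoms: N,O-dimethylhydroxylamine hydrochloride, CNOC.Cl
Why: Carbodiimide/HOBt amide coupling to a Weinreb amide, in which the amine outcompetes both hydroxyl groups as nucleophile and HOBt suppresses epimerisation.

Step 4
Reactants: 6 (R)-3-(3-bromo-4-hydroxyphenyl)-2-hydroxy-N-methoxy-N-methylpropanamide
Product: 7 (R)-3-[3-bromo-4-(methoxymethoxy)phenyl]-N-methoxy-2-(methoxymethoxy)-N-methylpropanamide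
Conditions: MOMCl (3 equiv), i-Pr2NEt, CH2Cl2, 0 °C to rt
Reagents that add atoms: chloromethyl methyl ether (MOMCl), COCCl
Why: MOM ether formation (O-alkylation under amine base) caps the phenol and the secondary alcohol without touching the amide or the α-stereocentre.

Step 5
Reactants: 8 4,6-dibromoresorcinol
Product: 9 1,5-dibromo-2,4-bis(methoxymethoxy)benzene
Conditions: MOMCl (2.5 equiv), i-Pr2NEt, CH2Cl2, 0 °C to rt
Reagents that add atoms: chloromethyl methyl ether (MOMCl), COCCl
Why: MOM ether formation on both equivalent phenols gives a symmetric dibromide whose ortho-acetal oxygens later support the aryllithium.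

Step 6
Reactants: 9 1,5-dibromo-2,4-bis(methoxymethoxy)benzene, 7 (R)-3-[3-bromo-4-(methoxymethoxy)phenyl]-N-methoxy-2-(methoxymethoxy)-N-methylpropanamide
Product: 11 (R)-1-[5-bromo-2,4-bis(methoxymethoxy)phenyl]-3-[3-bromo-4-(methoxymethoxy)phenyl]-2-(methoxymethoxy)propan-1-one, via aryllithium 10 (not isolated)
Conditions: 9 (1.2 equiv), n-BuLi (1.15 equiv), THF, −78 °C; then 7, −78 to −40 °C; sat. aq NH4Cl
Reagents that add atoms: none
Why: Bromine–lithium exchange and Weinreb ketone synthesis, in which the two C–Br bonds of symmetric 9 are equivalent so that one exchange defines the acyl carbon (future C4a) and leaves the other bromine exactly at the future C6, the ortho-OMOM group stabilises 10, and the N-methoxy-N-methylamide prevents over-addition and leaves the α-alkoxy stereocentre untouched at low temperature.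

Step 7
Reactants: 11 (R)-1-[5-bromo-2,4-bis(methoxymethoxy)phenyl]-3-[3-bromo-4-(methoxymethoxy)phenyl]-2-(methoxymethoxy)propan-1-one
Product: 12 (R)-1-(5-bromo-2,4-dihydroxyphenyl)-3-(3-bromo-4-hydroxyphenyl)-2-hydroxypropan-1-one
Conditions: conc. HCl (cat.), MeOH, 50 °C
Reagents that add atoms: none
Why: Acid-catalysed acetal exchange with methanol removes all four MOM groups at a stage where no acid-sensitive prenyl group is present, and the chelated α-ketol should keep its configuration under mild acid.

Step 8
Reactants: 12 (R)-1-(5-bromo-2,4-dihydroxyphenyl)-3-(3-bromo-4-hydroxyphenyl)-2-hydroxypropan-1-one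
Product: 14 (2R,3R)-6-bromo-2-(3-bromo-4-hydroxyphenyl)-3,7-dihydroxy-2,3-dihydro-4H-chromen-4-one, via p-quinone methide 13 (not isolated)
Conditions: DDQ (1.05 equiv), 4 Å MS, 1,4-dioxane, rt to 50 °C
Reagents that add atoms: none
Why: DDQ forms a charge-transfer complex with the only non-acylated phenol (ring B) and takes a hydride from the para-benzylic C2–H while the ring-B hydroxyl loses its proton, which gives p-quinone methide 13. The ortho-OH of ring A then adds to the methide carbon C2 in a 6-exo-trig oxa-1,6-addition that forms O1–C2, closes ring C and restores the aromaticity of ring B. The closest known reaction type is the quinone-mediated dehydrogenative cycloetherification of p-hydroxyphenylalkanes (phenolic 1,3-diarylpropanes to flavans, lignan diols to tetrahydrofurans). C3 is not touched and controls C2: in the half-chair transition state the aryl group and the 3-OH both lie pseudo-equatorial, and since the addition is reversible through 13 (the species through which 4'-hydroxydihydroflavonols epimerise at C2 only), the mixture should settle on the diequatorial 2,3-trans (2R,3R) isomer. Chemoselectivity is secured by the substrate, since C2–H2 is its only benzylic position (C6 and C3' carry Br instead of prenyl, so chromene formation is impossible), ring A is deactivated by the acyl group, the 3-OH could only close a strained oxirane, and the future 7-OH cannot reach C2. One equivalent of oxidant and a base-free medium are needed to hold back further dehydrogenation of ring C and a proton shift in 13 that would erase C3.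

Step 9
Reactants: 14 (2R,3R)-6-bromo-2-(3-bromo-4-hydroxyphenyl)-3,7-dihydroxy-2,3-dihydro-4H-chromen-4-one
Product: 15 (2R,3R)-6-bromo-2-[3-bromo-4-(tert-butyldimethylsilyloxy)phenyl]-7-(tert-butyldimethylsilyloxy)-3-hydroxy-2,3-dihydro-4H-chromen-4-one
Conditions: TBSCl (2.2 equiv), imidazole, DMF, 0 °C
Reagents that add atoms: tert-butyldimethylsilyl chloride (TBSCl), CC(C)(C)[Si](C)(C)Cl
Why: Imidazole-promoted silyl ether formation, in which the two acidic phenols react far faster than the hindered, hydrogen-bonded 3-OH, and capping the 4'-OH blocks quinone methide ring opening and so locks C2 for the hot coupling step.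

Step 10
Reactants: 15 (2R,3R)-6-bromo-2-[3-bromo-4-(tert-butyldimethylsilyloxy)phenyl]-7-(tert-butyldimethylsilyloxy)-3-hydroxy-2,3-dihydro-4H-chromen-4-one
Product: 16 (2R,3R)-7-(tert-butyldimethylsilyloxy)-2-[4-(tert-butyldimethylsilyloxy)-3-(3-methylbut-2-en-1-yl)phenyl]-3-hydroxy-6-(3-methylbut-2-en-1-yl)-2,3-dihydro-4H-chromen-4-one
Conditions: prenylSnBu3 (3 equiv), Pd(PPh3)4 (10 mol %), toluene, 105 °C
Reagents that add atoms: tributyl(3-methylbut-2-en-1-yl)stannane, CCCC[Sn](CCCC)(CCCC)CC=C(C)C
Why: Twofold Migita–Kosugi–Stille allylation under neutral conditions, in which oxidative addition at both aryl C–Br bonds, transmetalation and reductive elimination at the less hindered CH2 terminus should place linear prenyl groups at C6 and C3', with no acid, base or oxidant that could touch the ketol or the stereocentres.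

Step 11
Reactants: 16 (2R,3R)-7-(tert-butyldimethylsilyloxy)-2-[4-(tert-butyldimethylsilyloxy)-3-(3-methylbut-2-en-1-yl)phenyl]-3-hydroxy-6-(3-methylbut-2-en-1-yl)-2,3-dihydro-4H-chromen-4-one
Product: 17 lespeflorin B1
Conditions: TBAF/AcOH (1:1, 2.5 equiv), THF, 0 °C
Reagents that add atoms: none
Why: Fluoride-induced desilylation buffered by acetic acid frees both phenols without strong acid (no chroman formation from the o-prenylphenols) and without free base (no enolisation at C3, no ring opening at C2).

**Compound list**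

1 | D-tyrosine, (R)-2-amino-3-(4-hydroxyphenyl)propanoic acid | N[C@H](Cc1ccc(O)cc1)C(=O)O | starting material
2 | 3-bromo-D-tyrosine, (R)-2-amino-3-(3-bromo-4-hydroxyphenyl)propanoic acid | N[C@H](Cc1ccc(O)c(Br)c1)C(=O)O | intermediate
3 | diazonium carboxylate, (R)-2-(3-bromo-4-hydroxyphenyl)-1-carboxylatoethanediazonium | N#[N+][C@H](Cc1ccc(O)c(Br)c1)C(=O)[O-] | intermediate
4 | alpha-lactone, (S)-3-(3-bromo-4-hydroxybenzyl)oxiran-2-one | O=C1O[C@H]1Cc1ccc(O)c(Br)c1 | intermediate
5 | (R)-3-(3-bromo-4-hydroxyphenyl)-2-hydroxypropanoic acid | O[C@H](Cc1ccc(O)c(Br)c1)C(=O)O | intermediate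
6 | (R)-3-(3-bromo-4-hydroxyphenyl)-2-hydroxy-N-methoxy-N-methylpropanamide | O[C@H](Cc1ccc(O)c(Br)c1)C(=O)N(C)OC | intermediate
7 | (R)-3-[3-bromo-4-(methoxymethoxy)phenyl]-N-methoxy-2-(methoxymethoxy)-N-methylpropanamide | COCO[C@H](Cc1ccc(OCOC)c(Br)c1)C(=O)N(C)OC | intermediate
8 | 4,6-dibromoresorcinol (4,6-dibromobenzene-1,3-diol) | Oc1cc(O)c(Br)cc1Br | starting material
9 | 1,5-dibromo-2,4-bis(methoxymethoxy)benzene | COCOc1cc(OCOC)c(Br)cc1Br | intermediate
10 | aryllithium, [5-bromo-2,4-bis(methoxymethoxy)phenyl]lithium | [Li]c1cc(Br)c(OCOC)cc1OCOC | intermediate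
11 | (R)-1-[5-bromo-2,4-bis(methoxymethoxy)phenyl]-3-[3-bromo-4-(methoxymethoxy)phenyl]-2-(methoxymethoxy)propan-1-one | COCO[C@H](Cc1ccc(OCOC)c(Br)c1)C(=O)c1cc(Br)c(OCOC)cc1OCOC | intermediate
12 | (R)-1-(5-bromo-2,4-dihydroxyphenyl)-3-(3-bromo-4-hydroxyphenyl)-2-hydroxypropan-1-one | O[C@H](Cc1ccc(O)c(Br)c1)C(=O)c1cc(Br)c(O)cc1O | intermediate
13 | p-quinone methide, 2-bromo-4-[(2R)-3-(5-bromo-2,4-dihydroxyphenyl)-2-hydroxy-3-oxopropylidene]cyclohexa-2,5-dien-1-one (exocyclic C=C geometry not defined) | O=C1C=CC(=C[C@@H](O)C(=O)c2cc(Br)c(O)cc2O)C=C1Br | intermediate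
14 | (2R,3R)-6-bromo-2-(3-bromo-4-hydroxyphenyl)-3,7-dihydroxy-2,3-dihydro-4H-chromen-4-one | Oc1ccc([C@H]2Oc3cc(O)c(Br)cc3C(=O)[C@@H]2O)cc1Br | intermediate
15 | (2R,3R)-6-bromo-2-[3-bromo-4-(tert-butyldimethylsilyloxy)phenyl]-7-(tert-butyldimethylsilyloxy)-3-hydroxy-2,3-dihydro-4H-chromen-4-one | CC(C)(C)[Si](C)(C)Oc1ccc([C@H]2Oc3cc(O[Si](C)(C)C(C)(C)C)c(Br)cc3C(=O)[C@@H]2O)cc1Br | intermediate
16 | (2R,3R)-7-(tert-butyldimethylsilyloxy)-2-[4-(tert-butyldimethylsilyloxy)-3-(3-methylbut-2-en-1-yl)phenyl]-3-hydroxy-6-(3-methylbut-2-en-1-yl)-2,3-dihydro-4H-chromen-4-one | CC(C)=CCc1cc([C@H]2Oc3cc(O[Si](C)(C)C(C)(C)C)c(CC=C(C)C)cc3C(=O)[C@@H]2O)ccc1O[Si](C)(C)C(C)(C)C | intermediate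
17 | lespeflorin B1, (2R,3R)-3,7-dihydroxy-2-[4-hydroxy-3-(3-methylbut-2-en-1-yl)phenyl]-6-(3-methylbut-2-en-1-yl)-2,3-dihydro-4H-chromen-4-one | CC(C)=CCc1cc([C@H]2Oc3cc(O)c(CC=C(C)C)cc3C(=O)[C@@H]2O)ccc1O | target

**Step count and risks**

Total step count: 11. Longest linear sequence: 10 (steps 1–4 and 6–11; step 5 is the side branch).

**Steps most likely to fail**

**Step 8.**
- What may go wrong: hydride abstraction may be too slow on the bromine-deactivated ring B. Further dehydrogenation of the closed ring, or a proton shift in the quinone methide that erases the C3 configuration, may compete.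
- Fallback: ring C is closed by epoxide opening instead of C–H oxidation. The fallback sets out from 10 (made from 9 as in step 6), which is quenched with N-methoxy-N-methylacetamide to give 1-[5-bromo-2,4-bis(methoxymethoxy)phenyl]ethan-1-one F1. Commercial 3-bromo-4-hydroxybenzaldehyde is protected with MOMCl/i-Pr2NEt to 3-bromo-4-(methoxymethoxy)benzaldehyde F2. Claisen–Schmidt condensation (KOH, EtOH) joins the two to (E)-1-[5-bromo-2,4-bis(methoxymethoxy)phenyl]-3-[3-bromo-4-(methoxymethoxy)phenyl]prop-2-en-1-one F3. Juliá–Colonna epoxidation (poly-L-leucine, urea–H2O2, DBU, THF) should give [5-bromo-2,4-bis(methoxymethoxy)phenyl]{(2R,3S)-3-[3-bromo-4-(methoxymethoxy)phenyl]oxiran-2-yl}methanone F4. HCl in MeOH then removes the MOM groups, and the freed ortho-OH opens the epoxide at the benzylic carbon with inversion, which comes back to the route at 14.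

**Step 10.**
- What may go wrong: transmetalation of the hindered prenylstannane next to the bulky silyloxy groups may be slow. Coupling may occur through the tertiary terminus of the prenyl unit. Palladium hydride may move the double bond into conjugation.
- Fallback: the C–C bond and the trisubstituted alkene are made separately. The fallback sets out from 15. A twofold Stille coupling with the unhindered, terminus-degenerate allyltributylstannane (Pd(PPh3)4, toluene, 105 °C) gives (2R,3R)-6-allyl-2-[3-allyl-4-(tert-butyldimethylsilyloxy)phenyl]-7-(tert-butyldimethylsilyloxy)-3-hydroxy-2,3-dihydro-4H-chromen-4-one F5. A twofold olefin cross-metathesis with excess 2-methyl-2-butene (Grubbs second-generation catalyst, CH2Cl2, 40 °C) converts both allyl groups into prenyl groups and comes back to the route at 16.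

**Step 6.**
- What may go wrong: bromine–lithium scrambling may occur between the aryllithium and the ring-B C–Br bond during a slow addition to the hindered amide. Proton transfer may quench the aryllithium.
- Fallback: a much faster electrophile is used and the oxidation state is corrected afterwards. The fallback sets out from 7, which DIBAL-H (toluene, −78 °C) reduces to (R)-3-[3-bromo-4-(methoxymethoxy)phenyl]-2-(methoxymethoxy)propanal F6. Addition of 10 at −78 °C gives (2R)-1-[5-bromo-2,4-bis(methoxymethoxy)phenyl]-3-[3-bromo-4-(methoxymethoxy)phenyl]-2-(methoxymethoxy)propan-1-ol F7, as carbinol epimers of no consequence. Dess–Martin oxidation comes back to the route at 11.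

**Further compounds**

F1 | step 8 | 1-[5-bromo-2,4-bis(methoxymethoxy)phenyl]ethan-1-one | CC(=O)c1cc(Br)c(OCOC)cc1OCOC
F2 | step 8 | 3-bromo-4-(methoxymethoxy)benzaldehyde | COCOc1ccc(C=O)cc1Br
F3 | step 8 | (E)-1-[5-bromo-2,4-bis(methoxymethoxy)phenyl]-3-[3-bromo-4-(methoxymethoxy)phenyl]prop-2-en-1-one | COCOc1ccc(/C=C/C(=O)c2cc(Br)c(OCOC)cc2OCOC)cc1Br
F4 | step 8 | [5-bromo-2,4-bis(methoxymethoxy)phenyl]{(2R,3S)-3-[3-bromo-4-(methoxymethoxy)phenyl]oxiran-2-yl}methanone | O=C(c1cc(Br)c(OCOC)cc1OCOC)[C@@H]2O[C@H]2c3ccc(OCOC)c(Br)c3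
F5 | step 10 | (2R,3R)-6-allyl-2-[3-allyl-4-(tert-butyldimethylsilyloxy)phenyl]-7-(tert-butyldimethylsilyloxy)-3-hydroxy-2,3-dihydro-4H-chromen-4-one | C=CCc1cc([C@H]2Oc3cc(O[Si](C)(C)C(C)(C)C)c(CC=C)cc3C(=O)[C@@H]2O)ccc1O[Si](C)(C)C(C)(C)C
F6 | step 6 | (R)-3-[3-bromo-4-(methoxymethoxy)phenyl]-2-(methoxymethoxy)propanal | COCO[C@H](Cc1ccc(OCOC)c(Br)c1)C=O
F7 | step 6 | (2R)-1-[5-bromo-2,4-bis(methoxymethoxy)phenyl]-3-[3-bromo-4-(methoxymethoxy)phenyl]-2-(methoxymethoxy)propan-1-ol (C1 epimers) | COCO[C@H](Cc1ccc(OCOC)c(Br)c1)C(O)c1cc(Br)c(OCOC)cc1OCOC
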